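The core is numbered as 3,7-dioxabicyclo[3.3.0]octane (C2 carries the guaiacyl group, C6 the prenyloxy-aryl group). Ring A is cut at C1–C2 and O3–C2, leaving a trans-2-aryl-3-(hydroxymethyl)-2,3-dihydrofuran that is ring B (O7, C6, C5, C1, C8). Ring B is made by ring expansion: its C6–O7–C8 unit is first built as an aryl vinyl oxirane. Flash pyrolysis breaks the oxirane C6–C8 bond to a carbonyl ylide, whose electrocyclisation onto the acrylate forms C6–C5. The three-membered ring thus grows into the five-membered one and both ring B stereocentres arise together. The oxirane comes from a vinylogous Darzens reaction of silyl-protected vanillin.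

Key step: step 3

Remark (assumption): Burkholderia cepacia lipase is taken to acetylate the (3R)-configured primary alcohol faster, as its empirical size rule for 2-substituted primary alcohols predicts; the route is written for this sense.
Remark: compounds 4 to 8 are racemates; their SMILES show the enantiomer that is carried on after the resolution in step 6. Atom numbers C1 to C8 in the Why lines are those of the target core.

Step 1
Reactants: 1 vanillin
Product: 2 3-methoxy-4-(triisopropylsilyloxy)benzaldehyde
Conditions: TIPSCl, imidazole, DMF, rt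
Reagents that add atoms: triisopropylsilyl chloride, CC(C)[Si](Cl)(C(C)C)C(C)C
Why: Silyl ether formation on the phenol installs a group that should survive strong base, heat, hydride and Lewis acid and is later removed by fluoride; no stereocentre is involved.

Step 2
Reactants: 2 3-methoxy-4-(triisopropylsilyloxy)benzaldehyde; 3 methyl (E)-4-bromobut-2-enoate
Product: 4 methyl (E)-3-{3-[3-methoxy-4-(triisopropylsilyloxy)phenyl]oxiran-2-yl}prop-2-enoate (racemic, both oxirane diastereomers)
Conditions: LiN(iPr)2, THF, −78 °C; 3, then 2; −78 → 0 °C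
Reagents that add atoms: none
Why: Vinylogous Darzens condensation, in which γ-deprotonated 3 adds through its bromine-bearing carbon to the non-enolisable aldehyde and the alkoxide displaces bromide (3-exo-tet); the two oxirane stereocentres need no control because both are erased in step 3.

Step 3
Reactants: 4 vinyl oxirane
Product: 6 methyl rac-(2S,3R)-2-[3-methoxy-4-(triisopropylsilyloxy)phenyl]-2,3-dihydrofuran-3-carboxylate (cis), via carbonyl ylide 5 (not isolated)
Conditions: flash vacuum pyrolysis, 500 °C, 0.01 mbar, silica tube, cold trap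
Reagents that add atoms: none
Why: Thermal conrotatory opening of the oxirane C6–C8 bond should give the carbonyl ylide 5, stabilised by the aryl donor on C6 and the acrylate acceptor on C8, and its 6π disrotatory 1,5-electrocyclisation onto the alkene forms the C6–C5 bond, so the three-membered O7/C6/C8 ring grows by the alkene carbons C1 and C5 into the 2,3-dihydrofuran. The closest known reaction type is the thermal vinyl oxirane to 2,3-dihydrofuran rearrangement. The only ring closed is ring B, five-membered, by electrocyclisation of the five-atom C6–O7–C8–C1–C5 system. The new stereocentres C6 and C5 should come out cis because the ylide reacts with its aryl group outside while the (E)-alkene holds the ester outside, and disrotation turns both to the same face; the absolute sense is not controlled here and is settled by the resolution in step 6. The step needs C–C and not C–O cleavage of the oxirane, which the push-pull substitution secures, and both oxirane diastereomers converge on the same ylide; the short gas-phase contact time should keep the heat- and acid-sensitive enol ether from reacting further.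

Step 4
Reactants: 6 cis dihydrofuran ester
Product: 7 methyl rac-(2S,3S)-2-[3-methoxy-4-(triisopropylsilyloxy)phenyl]-2,3-dihydrofuran-3-carboxylate (trans)
Conditions: DBU, toluene, 80 °C
Reagents that add atoms: none
Why: Base-mediated epimerisation (thermodynamic equilibration through the ester dienolate with reprotonation at the α-carbon) should invert only the ester-bearing carbon (future C5) to the trans isomer, in which aryl and ester no longer eclipse, while C6 is untouched and the non-nucleophilic amidine spares the aryl silyl ether.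

Step 5
Reactants: 7 trans dihydrofuran ester
Product: 8 rac-{(2S,3R)-2-[3-methoxy-4-(triisopropylsilyloxy)phenyl]-2,3-dihydrofuran-3-yl}methanol (trans)
Conditions: iBu2AlH, CH2Cl2, −78 → 0 °C; aq. potassium sodium tartrate
Reagents that add atoms: none
Why: Hydride reduction of the ester to the primary alcohol, which touches no stereocentre and should leave the enol ether and the aryl silyl ether intact.

Step 6
Reactants: 8 racemic trans alcohol
Product: 9 {(2S,3R)-2-[3-methoxy-4-(triisopropylsilyloxy)phenyl]-2,3-dihydrofuran-3-yl}methyl acetate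
Conditions: Burkholderia cepacia lipase (immobilised), vinyl acetate, tBuOMe, rt, stopped just below half conversion
Reagents that add atoms: vinyl acetate, CC(=O)OC=C
Why: Lipase-catalysed kinetic resolution by irreversible transesterification, in which the (3R)-alcohol should be acetylated faster, so that the acetate carries the (2S,3R) configuration that becomes C6 (S) and C5 (R) of the target while the unreacted (2R,3S)-alcohol is removed by chromatography.

Step 7
Reactants: 9 (2S,3R)-acetate
Product: 10 {(2S,3R)-2-[3-methoxy-4-(triisopropylsilyloxy)phenyl]-2,3-dihydrofuran-3-yl}methanol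
Conditions: iBu2AlH, CH2Cl2, −78 °C; aq. potassium sodium tartrate
Reagents that add atoms: none
Why: Reductive cleavage of the acetate (ester reduction) frees the alcohol without the alkoxide bases that would attack the aryl silyl ether, and no stereocentre is affected.

Step 8
Reactants: 11 4-formyl-2-methoxyphenyl 2-methylpropanoate (vanillin isobutyrate)
Product: 12 4-(dimethoxymethyl)-2-methoxyphenyl 2-methylpropanoate
Conditions: HC(OMe)3, p-TsOH (cat.), CH2Cl2, rt; then Et3N
Reagents that add atoms: trimethyl orthoformate, COC(OC)OC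
Why: Acid-catalysed acetalisation with the orthoformate as methoxy donor and water scavenger, under anhydrous conditions that the hindered aryl ester should tolerate.

Step 9
Reactants: 10 (2S,3R)-dihydrofuranyl methanol; 12 aryl dimethyl acetal
Product: 14 4-{(1S,2R,5R,6S)-8-methoxy-6-[3-methoxy-4-(triisopropylsilyloxy)phenyl]-3,7-dioxabicyclo[3.3.0]octan-2-yl}-2-methoxyphenyl 2-methylpropanoate (C8 epimers), via mixed acetal 13 (not isolated)
Conditions: Me3SiOTf (cat.), CH2Cl2, −78 °C; then Et3N
Reagents that add atoms: none
Why: Acetal exchange gives 13, its ionisation gives an O3=C2 oxocarbenium ion, and the enol ether carbon C1 attacks it in a Prins-type cyclisation (5-endo at the oxocarbenium) that closes ring A on the face fixed by C5 (cis fusion, C1) and should place the aryl group on the concave face under kinetic control at low temperature (C2 R, endo), the resulting C8 oxocarbenium being trapped by methanol.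

Step 10
Reactants: 14 furofuran methyl acetal
Product: 15 4-{(1R,2R,5R,6S)-6-[3-methoxy-4-(triisopropylsilyloxy)phenyl]-3,7-dioxabicyclo[3.3.0]octan-2-yl}-2-methoxyphenyl 2-methylpropanoate
Conditions: Et3SiH, BF3·OEt2, CH2Cl2, −78 °C
Reagents that add atoms: none
Why: Ionic hydrogenation of the cyclic acetal, in which BF3 ionises the C8 methoxy group and the silane delivers hydride so that C8 becomes CH2, while the low temperature and the electron-poor acyloxy-aryl group should keep the endo centre C2 from ionising.

Step 11
Reactants: 15 silyl ether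
Product: 16 4-[(1R,2R,5R,6S)-6-(4-hydroxy-3-methoxyphenyl)-3,7-dioxabicyclo[3.3.0]octan-2-yl]-2-methoxyphenyl 2-methylpropanoate
Conditions: Bu4NF, AcOH, THF, 0 °C
Reagents that add atoms: none
Why: Fluoride-mediated cleavage of the aryl silyl ether, buffered with acetic acid so that no phenoxide is present to attack the aryl ester, with all stereocentres untouched.

Step 12
Reactants: 16 phenol; 17 3-methylbut-2-en-1-ol (prenol)
Product: 18 4-{(1R,2R,5R,6S)-6-[3-methoxy-4-(3-methylbut-2-enyloxy)phenyl]-3,7-dioxabicyclo[3.3.0]octan-2-yl}-2-methoxyphenyl 2-methylpropanoate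
Conditions: PPh3, DIAD, THF, 0 °C → rt
Reagents that add atoms: none
Why: Mitsunobu etherification of the phenol at the primary allylic carbon of prenol, under neutral conditions that should avoid both phenoxide-mediated acyl transfer and the acids to which an aryl prenyl ether is sensitive.

Step 13
Reactants: 18 prenyl ether isobutyrate
Product: 19 4-{(1R,2R,5R,6S)-6-[3-methoxy-4-(3-methylbut-2-enyloxy)phenyl]-3,7-dioxabicyclo[3.3.0]octan-2-yl}-2-methoxyphenol (target)
Conditions: K2CO3 (cat.), MeOH, rt
Reagents that add atoms: none
Why: Base-catalysed methanolysis (transesterification) of the aryl ester should free the phenol, the prenyl ether and the benzylic ethers of the core being stable to carbonate in methanol at room temperature.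

Compound list
1 | vanillin (4-hydroxy-3-methoxybenzaldehyde) | COc1cc(C=O)ccc1O | starting material
2 | 3-methoxy-4-(triisopropylsilyloxy)benzaldehyde | COc1cc(C=O)ccc1O[Si](C(C)C)(C(C)C)C(C)C | intermediate
3 | methyl (E)-4-bromobut-2-enoate | COC(=O)/C=C/CBr | starting material
4 | methyl (E)-3-{3-[3-methoxy-4-(triisopropylsilyloxy)phenyl]oxiran-2-yl}prop-2-enoate, racemic, both oxirane diastereomers | COC(=O)/C=C/C1OC1c1ccc(O[Si](C(C)C)(C(C)C)C(C)C)c(OC)c1 | intermediate
5 | carbonyl ylide from opening of the oxirane C–C bond of 4 (zwitterion, not isolated) | COC(=O)/C=C/C=[O+][CH-]c1ccc(O[Si](C(C)C)(C(C)C)C(C)C)c(OC)c1 | intermediate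
6 | methyl rac-(2S,3R)-2-[3-methoxy-4-(triisopropylsilyloxy)phenyl]-2,3-dihydrofuran-3-carboxylate (cis) | COC(=O)[C@@H]1C=CO[C@@H]1c1ccc(O[Si](C(C)C)(C(C)C)C(C)C)c(OC)c1 | intermediate
7 | methyl rac-(2S,3S)-2-[3-methoxy-4-(triisopropylsilyloxy)phenyl]-2,3-dihydrofuran-3-carboxylate (trans) | COC(=O)[C@H]1C=CO[C@@H]1c1ccc(O[Si](C(C)C)(C(C)C)C(C)C)c(OC)c1 | intermediate
8 | rac-{(2S,3R)-2-[3-methoxy-4-(triisopropylsilyloxy)phenyl]-2,3-dihydrofuran-3-yl}methanol (trans) | OC[C@H]1C=CO[C@@H]1c1ccc(O[Si](C(C)C)(C(C)C)C(C)C)c(OC)c1 | intermediate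
9 | {(2S,3R)-2-[3-methoxy-4-(triisopropylsilyloxy)phenyl]-2,3-dihydrofuran-3-yl}methyl acetate | CC(=O)OC[C@H]1C=CO[C@@H]1c1ccc(O[Si](C(C)C)(C(C)C)C(C)C)c(OC)c1 | intermediate
10 | {(2S,3R)-2-[3-methoxy-4-(triisopropylsilyloxy)phenyl]-2,3-dihydrofuran-3-yl}methanol, single enantiomer | OC[C@H]1C=CO[C@@H]1c1ccc(O[Si](C(C)C)(C(C)C)C(C)C)c(OC)c1 | intermediate
11 | 4-formyl-2-methoxyphenyl 2-methylpropanoate (vanillin isobutyrate) | CC(C)C(=O)Oc1ccc(C=O)cc1OC | starting material
12 | 4-(dimethoxymethyl)-2-methoxyphenyl 2-methylpropanoate | CC(C)C(=O)Oc1ccc(C(OC)OC)cc1OC | intermediate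
13 | mixed acetal of 10 and 12, 4-[methoxy({(2S,3R)-2-[3-methoxy-4-(triisopropylsilyloxy)phenyl]-2,3-dihydrofuran-3-yl}methoxy)methyl]-2-methoxyphenyl 2-methylpropanoate, both acetal epimers (not isolated) | COC(OC[C@H]1C=CO[C@@H]1c1ccc(O[Si](C(C)C)(C(C)C)C(C)C)c(OC)c1)c1ccc(OC(=O)C(C)C)c(OC)c1 | intermediate
14 | 4-{(1S,2R,5R,6S)-8-methoxy-6-[3-methoxy-4-(triisopropylsilyloxy)phenyl]-3,7-dioxabicyclo[3.3.0]octan-2-yl}-2-methoxyphenyl 2-methylpropanoate, C8 epimers | COc1cc([C@@H]2OC[C@H]3[C@@H]2C(OC)O[C@@H]3c2ccc(O[Si](C(C)C)(C(C)C)C(C)C)c(OC)c2)ccc1OC(=O)C(C)C | intermediate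
15 | 4-{(1R,2R,5R,6S)-6-[3-methoxy-4-(triisopropylsilyloxy)phenyl]-3,7-dioxabicyclo[3.3.0]octan-2-yl}-2-methoxyphenyl 2-methylpropanoate | COc1cc([C@@H]2OC[C@H]3[C@@H]2CO[C@@H]3c2ccc(O[Si](C(C)C)(C(C)C)C(C)C)c(OC)c2)ccc1OC(=O)C(C)C | intermediate
16 | 4-[(1R,2R,5R,6S)-6-(4-hydroxy-3-methoxyphenyl)-3,7-dioxabicyclo[3.3.0]octan-2-yl]-2-methoxyphenyl 2-methylpropanoate | COc1cc([C@@H]2OC[C@H]3[C@@H]2CO[C@@H]3c2ccc(O)c(OC)c2)ccc1OC(=O)C(C)C | intermediate
17 | 3-methylbut-2-en-1-ol (prenol) | CC(C)=CCO | starting material
18 | 4-{(1R,2R,5R,6S)-6-[3-methoxy-4-(3-methylbut-2-enyloxy)phenyl]-3,7-dioxabicyclo[3.3.0]octan-2-yl}-2-methoxyphenyl 2-methylpropanoate | COc1cc([C@@H]2OC[C@H]3[C@@H]2CO[C@@H]3c2ccc(OCC=C(C)C)c(OC)c2)ccc1OC(=O)C(C)C | intermediate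
19 | 4-{(1R,2R,5R,6S)-6-[3-methoxy-4-(3-methylbut-2-enyloxy)phenyl]-3,7-dioxabicyclo[3.3.0]octan-2-yl}-2-methoxyphenol | COc1cc([C@@H]2OC[C@H]3[C@@H]2CO[C@@H]3c2ccc(OCC=C(C)C)c(OC)c2)ccc1O | target

Total step count: 13. Longest linear sequence: 12 steps (steps 1 to 7 and 9 to 13, from vanillin); step 8 is a one-step side branch.

Steps most likely to fail

The pyrolysis of step 3 comes first. The heavy silylated oxirane may decompose while it is volatilised, or the dihydrofuran may fragment further in the hot zone, so that little product reaches the trap. The fallback keeps a ring expansion but starts from a cyclopropane. Setting out from 2, Wittig olefination with Ph3P=CHCHO should give (E)-3-[3-methoxy-4-(triisopropylsilyloxy)phenyl]prop-2-enal F1. Michael-initiated cyclopropanation with the ylide made from (2-methoxy-2-oxoethyl)dimethylsulfonium bromide and K2CO3 should then give racemic methyl 2-formyl-3-[3-methoxy-4-(triisopropylsilyloxy)phenyl]cyclopropane-1-carboxylate F2. A Cloke–Wilson rearrangement with catalytic Sc(OTf)3 in CH2Cl2, in which the formyl oxygen opens the bond between the formyl-bearing and the aryl-bearing carbon, should give the dihydrofuran ester. The route is rejoined at 7; any 6 formed with it is converged by step 4.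

The enzymatic resolution of step 6 comes second. The lipase may discriminate the enantiomers only weakly, or prefer the other one, so that the acetate is not enantiopure. The fallback is a covalent resolution. Setting out from 8, esterification with (S)-2-methoxy-2-phenylacetic acid (DCC, DMAP, CH2Cl2) should give two diastereomeric esters that are separated by chromatography or crystallisation. The diastereomer {(2S,3R)-2-[3-methoxy-4-(triisopropylsilyloxy)phenyl]-2,3-dihydrofuran-3-yl}methyl (S)-2-methoxy-2-phenylacetate F3 is then cleaved with iBu2AlH at −78 °C, and the route is rejoined at 10.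

The epimerisation of step 4 comes third. Proton exchange with the amidine base may be slow, or reprotonation may occur at the remote enol ether carbon, which moves the double bond into conjugation with the ester and destroys the stereocentre. The fallback equilibrates at the aldehyde oxidation level, where a much weaker base suffices. Setting out from 6, iBu2AlH (one equivalent, CH2Cl2, −78 °C) should give the cis aldehyde rac-(2S,3R)-2-[3-methoxy-4-(triisopropylsilyloxy)phenyl]-2,3-dihydrofuran-3-carbaldehyde F4. Et3N in CH2Cl2 should equilibrate it to the trans aldehyde rac-(2S,3S)-2-[3-methoxy-4-(triisopropylsilyloxy)phenyl]-2,3-dihydrofuran-3-carbaldehyde F5. NaBH4 in EtOH at 0 °C then gives the alcohol, and the route is rejoined at 8.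

Further compounds
F1 | step 3 | (E)-3-[3-methoxy-4-(triisopropylsilyloxy)phenyl]prop-2-enal | O=C/C=C/c1ccc(O[Si](C(C)C)(C(C)C)C(C)C)c(OC)c1
F2 | step 3 | methyl rac-2-formyl-3-[3-methoxy-4-(triisopropylsilyloxy)phenyl]cyclopropane-1-carboxylate (formyl and aryl trans, both epimers at the ester carbon) | COC(=O)C1[C@H](C=O)[C@H]1c1ccc(O[Si](C(C)C)(C(C)C)C(C)C)c(OC)c1
F3 | step 6 | {(2S,3R)-2-[3-methoxy-4-(triisopropylsilyloxy)phenyl]-2,3-dihydrofuran-3-yl}methyl (S)-2-methoxy-2-phenylacetate | CO[C@H](C(=O)OC[C@H]1C=CO[C@@H]1c1ccc(O[Si](C(C)C)(C(C)C)C(C)C)c(OC)c1)c1ccccc1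
F4 | step 4 | rac-(2S,3R)-2-[3-methoxy-4-(triisopropylsilyloxy)phenyl]-2,3-dihydrofuran-3-carbaldehyde (cis) | O=C[C@@H]1C=CO[C@@H]1c1ccc(O[Si](C(C)C)(C(C)C)C(C)C)c(OC)c1
F5 | step 4 | rac-(2S,3S)-2-[3-methoxy-4-(triisopropylsilyloxy)phenyl]-2,3-dihydrofuran-3-carbaldehyde (trans) | O=C[C@H]1C=CO[C@@H]1c1ccc(O[Si](C(C)C)(C(C)C)C(C)C)c(OC)c1
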